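The synthesis depends on cutting the central benzene ring at one bond between two oxygen-bearing carbons. In the target this ring has methoxy groups on C1, C2, C4 and C5 and indol-3-yl groups on the para carbons C3 and C6. C4–C5–C6–C1 therefore map onto a squarate four-membered ring, and C3–C2 onto a methoxyvinyl unit. The precursor is a 4-hydroxycyclobutenone (own numbering) with the 6-prenylindolyl group on C2, methoxy on C3 and a 1-(5-silyloxyindolyl)-2-methoxyvinyl group on C4, with every indole N–H and O–H silylated. Heating opens it to a dienylketene that closes the C1–C2 bond and aromatises, giving the hexasubstituted hydroquinone in one operation. O-Methylation and desilylation finish the synthesis.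

Key step: step 9

Abbreviations: TIPS = triisopropylsilyl; TIPSO = triisopropylsilyloxy; prenyl = 3-methylbut-2-en-1-yl.
Assumption: enol ether 15 is expected as a mixture of E and Z isomers (E drawn). Both are carried on together because step 7 resets the geometry. Compounds 9, 16, 19 and 21 are racemic, and the target has no stereocentre.
Design remark: in 17, 18 and 19 the methoxy group is deliberately cis to Br, Li or the ring carbon. This blocks anti elimination of LiOMe from 18, and the geometry is erased in step 9.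

Step 1
Reactants: 1 6-bromo-1H-indole
Product: 2 6-bromo-1-TIPS-indole
Conditions: NaH, TIPSCl, THF, 0 °C to rt
Reagents that add atoms: triisopropylsilyl chloride, CC(C)[Si](Cl)(C(C)C)C(C)C
Why: N-silylation of the sodium indolide is a standard protection that removes the acidic N–H before the organolithium steps and later shields C2, so that bromination and lithiation stay at C3.

Step 2
Reactants: 2 6-bromo-1-TIPS-indole; 3 1-bromo-3-methylbut-2-ene (prenyl bromide)
Product: 5 6-prenyl-1-TIPS-indole, via 6-lithio-1-TIPS-indole 4 (not isolated)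
Conditions: t-BuLi (2 equiv), THF, −78 °C; then 3, −78 °C to rt
Reagents that add atoms: none
Why: Bromine–lithium exchange followed by SN2 alkylation of the aryllithium at the unhindered primary carbon of the allylic bromide should give the linear prenyl arene, with the second equivalent of t-BuLi consuming the t-BuBr formed.

Step 3
Reactants: 5 6-prenyl-1-TIPS-indole
Product: 6 3-bromo-6-prenyl-1-TIPS-indole
Conditions: NBS (1.0 equiv), THF, −78 °C, dark
Reagents that add atoms: N-bromosuccinimide, O=C1CCC(=O)N1Br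
Why: In this electrophilic aromatic bromination C3 of the N-silylindole is by far the most nucleophilic carbon and C2 is blocked by the silyl group, so at low temperature without light or a nucleophilic co-solvent the trisubstituted prenyl alkene should not compete.

Step 4
Reactants: 6 3-bromo-6-prenyl-1-TIPS-indole; 7 dimethyl squarate
Product: 10 3-methoxy-4-(6-prenyl-1-TIPS-indol-3-yl)cyclobut-3-ene-1,2-dione, via 3-lithio-6-prenyl-1-TIPS-indole 8 (not isolated), via hydroxycyclobutenone adduct 9 (not isolated)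
Conditions: t-BuLi (2 equiv), THF, −78 °C; cannulated into 7, THF, −78 °C; aq NH4Cl; crude 9, cat. 2 M HCl, CH2Cl2, 0 °C; Et3N-washed SiO2
Reagents that add atoms: none
Why: Bromine–lithium exchange gives a 3-lithioindole held at C3 by the bulky N-silyl group, its 1,2-addition to a squarate carbonyl gives racemic carbinol 9, and acid-catalysed ionisation of this indolylic alcohol with loss of methanol (the usual squarate-to-cyclobutenedione transposition) erases that stereocentre and gives the dione.

Step 5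
Reactants: 11 5-hydroxy-1H-indole-3-carbaldehyde
Product: 12 1-TIPS-5-TIPSO-indole-3-carbaldehyde
Conditions: NaH (2.4 equiv), TIPSCl (2.3 equiv), THF–DMF, 0 °C to rt
Reagents that add atoms: triisopropylsilyl chloride, CC(C)[Si](Cl)(C(C)C)C(C)C
Why: Double silylation of the phenoxide and indolide masks both acidic hydrogens in one operation with groups that tolerate ylide, bromine, t-BuLi and heat and are all removed by fluoride at the end.

Step 6
Reactants: 12 1-TIPS-5-TIPSO-indole-3-carbaldehyde; 13 (methoxymethyl)triphenylphosphonium chloride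
Product: 15 3-(2-methoxyvinyl)-1-TIPS-5-TIPSO-indole (E drawn), via methoxymethylidene ylide 14 (not isolated)
Conditions: 13, NaN(SiMe3)2, THF, 0 °C; then 12, −78 °C to rt
Reagents that add atoms: none
Why: The Wittig reaction of the reactive methoxymethylidene ylide with N-protected indole-3-carbaldehydes is a reliable one-carbon homologation to the enol ether, and the non-nucleophilic amide base leaves the silyl groups intact.

Step 7
Reactants: 15 3-(2-methoxyvinyl)-1-TIPS-5-TIPSO-indole
Product: 17 3-[(Z)-1-bromo-2-methoxyvinyl]-1-TIPS-5-TIPSO-indole (Br cis to OMe), via vicinal dibromide 16 (not isolated)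
Conditions: Br2 (1.0 equiv), CH2Cl2, −78 °C; then DBU, −78 °C to rt; Et3N-washed SiO2
Reagents that add atoms: bromine, BrBr
Why: In this bromination–dehydrobromination of an enol ether, bromine adds to the most electron-rich π bond, the α-bromo ether carbon ionises readily, and DBU then removes the acidified indolylic hydrogen to give the β-bromo enol ether, in which the bulky indolyl group should sit trans to methoxy.

Step 8
Reactants: 17 3-[(Z)-1-bromo-2-methoxyvinyl]-1-TIPS-5-TIPSO-indole; 10 3-methoxy-4-(6-prenyl-1-TIPS-indol-3-yl)cyclobut-3-ene-1,2-dione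
Product: 19 rac-4-hydroxy-3-methoxy-4-[(Z)-2-methoxy-1-(1-TIPS-5-TIPSO-indol-3-yl)vinyl]-2-(6-prenyl-1-TIPS-indol-3-yl)cyclobut-2-en-1-one, via vinyllithium 18 (not isolated)
Conditions: 17 (1.2 equiv), t-BuLi (2 equiv per 17), THF, −78 °C; then 10, THF, −78 °C; aq NH4Cl at −78 °C
Reagents that add atoms: none
Why: Bromine–lithium exchange with retention gives a vinyllithium with lithium cis to methoxy, and its 1,2-addition should go to the ketone-like carbonyl C2 of 10 (next to C–OMe) rather than to C1, which is deactivated as a vinylogous ester, forming the carbinol stereocentre as a racemate that needs no control because step 9 destroys it.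

Step 9
Reactants: 19 rac-4-hydroxy-3-methoxy-4-[(Z)-2-methoxy-1-(1-TIPS-5-TIPSO-indol-3-yl)vinyl]-2-(6-prenyl-1-TIPS-indol-3-yl)cyclobut-2-en-1-one
Product: 22 2,5-dimethoxy-3-(1-TIPS-5-TIPSO-indol-3-yl)-6-(6-prenyl-1-TIPS-indol-3-yl)benzene-1,4-diol, via dienylketene 20 (not isolated), via cyclohexadienone 21 (not isolated)
Conditions: degassed toluene (0.01 M), 110 °C, Ar; crude 22 kept under Ar
Reagents that add atoms: none
Why: Heat breaks the C1–C4 bond of 19 in a conrotatory four-electron electrocyclic opening, and because the donor hydroxyl on C4 turns outward, the alkenyl group turns inward and ends cis to the ketene in 20. A disrotatory six-electron electrocyclisation then joins the ketene carbon to the CH(OMe) terminus, closing the six-membered carbocycle through the C1–C2 bond of the future central ring to give dienone 21, whose single ring C–H is lost by irreversible enolisation to the aromatic hydroquinone 22. This is the Moore-type thermal ring expansion of squarate-derived 4-alkenyl-4-hydroxycyclobutenones, a known route to highly substituted hydroquinones. No stereocentre survives, since the carbinol carbon of 19 becomes sp2 on opening, the transient centre of 21 disappears on enolisation and the alkene geometry is erased as well. The only selectivity needed is torquoselectivity, which the hydroxyl donor provides, because the para relation of the two indoles is already fixed in the connectivity of 19 and no indole carbon can reach the ketene through a six-membered transition state. Oxygen is excluded so that 22 is not oxidised to the quinone.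

Step 10
Reactants: 22 2,5-dimethoxy-3-(1-TIPS-5-TIPSO-indol-3-yl)-6-(6-prenyl-1-TIPS-indol-3-yl)benzene-1,4-diol
Product: 23 3-[2,3,5,6-tetramethoxy-4-(6-prenyl-1-TIPS-indol-3-yl)phenyl]-1-TIPS-5-TIPSO-indole
Conditions: Me2SO4, K2CO3, dry acetone, reflux, Ar
Reagents that add atoms: dimethyl sulfate, COS(=O)(=O)OC
Why: Williamson-type O-methylation of the two phenoxides with a small, reactive electrophile should overcome the flanking substituents, while anhydrous carbonate in acetone leaves the aryl and N-silyl groups in place so that the indole 5-oxygen cannot be methylated.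

Step 11
Reactants: 23 3-[2,3,5,6-tetramethoxy-4-(6-prenyl-1-TIPS-indol-3-yl)phenyl]-1-TIPS-5-TIPSO-indole
Product: 24 3-[2,3,5,6-tetramethoxy-4-(6-prenyl-1H-indol-3-yl)phenyl]-1H-indol-5-ol (target)
Conditions: TBAF (3.5 equiv), AcOH (3.5 equiv), THF, 0 °C to rt, Ar
Reagents that add atoms: none
Why: Fluoride-induced desilylation cleaves both N–Si bonds and the aryl O–Si bond in one operation, the acetic acid buffer keeps the freed 5-hydroxyindole from persisting as an oxidisable phenoxide, and the methyl ethers and the prenyl alkene are inert.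

Compound list
1 | 6-bromo-1H-indole | Brc1ccc2cc[nH]c2c1 | starting material
2 | 6-bromo-1-(triisopropylsilyl)indole | CC(C)[Si](C(C)C)(C(C)C)n1ccc2ccc(Br)cc21 | intermediate
3 | 1-bromo-3-methylbut-2-ene (prenyl bromide) | CC(C)=CCBr | starting material
4 | 6-lithio-1-(triisopropylsilyl)indole | CC(C)[Si](C(C)C)(C(C)C)n1ccc2ccc([Li])cc21 | intermediate
5 | 6-(3-methylbut-2-en-1-yl)-1-(triisopropylsilyl)indole | CC(C)=CCc1ccc2ccn([Si](C(C)C)(C(C)C)C(C)C)c2c1 | intermediate
6 | 3-bromo-6-(3-methylbut-2-en-1-yl)-1-(triisopropylsilyl)indole | CC(C)=CCc1ccc2c(Br)cn([Si](C(C)C)(C(C)C)C(C)C)c2c1 | intermediate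
7 | dimethyl squarate (3,4-dimethoxycyclobut-3-ene-1,2-dione) | COC1=C(OC)C(=O)C1=O | starting material
8 | 3-lithio-6-(3-methylbut-2-en-1-yl)-1-(triisopropylsilyl)indole | CC(C)=CCc1ccc2c([Li])cn([Si](C(C)C)(C(C)C)C(C)C)c2c1 | intermediate
9 | rac-4-hydroxy-2,3-dimethoxy-4-[6-prenyl-1-(triisopropylsilyl)indol-3-yl]cyclobut-2-en-1-one | COC1=C(OC)C(O)(c2cn([Si](C(C)C)(C(C)C)C(C)C)c3cc(CC=C(C)C)ccc23)C1=O | intermediate
10 | 3-methoxy-4-[6-prenyl-1-(triisopropylsilyl)indol-3-yl]cyclobut-3-ene-1,2-dione | COC1=C(c2cn([Si](C(C)C)(C(C)C)C(C)C)c3cc(CC=C(C)C)ccc23)C(=O)C1=O | intermediate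
11 | 5-hydroxy-1H-indole-3-carbaldehyde | O=Cc1c[nH]c2ccc(O)cc12 | starting material
12 | 1-(triisopropylsilyl)-5-(triisopropylsilyloxy)indole-3-carbaldehyde | O=Cc1cn([Si](C(C)C)(C(C)C)C(C)C)c2ccc(O[Si](C(C)C)(C(C)C)C(C)C)cc12 | intermediate
13 | (methoxymethyl)triphenylphosphonium chloride | COC[P+](c1ccccc1)(c1ccccc1)c1ccccc1.[Cl-] | starting material
14 | (methoxymethylidene)triphenylphosphorane | COC=P(c1ccccc1)(c1ccccc1)c1ccccc1 | intermediate
15 | 3-[(E)-2-methoxyvinyl]-1-(triisopropylsilyl)-5-(triisopropylsilyloxy)indole (E drawn, Z isomer expected alongside and used too) | CO/C=C/c1cn([Si](C(C)C)(C(C)C)C(C)C)c2ccc(O[Si](C(C)C)(C(C)C)C(C)C)cc12 | intermediate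
16 | 3-(1,2-dibromo-2-methoxyethyl)-1-(triisopropylsilyl)-5-(triisopropylsilyloxy)indole (racemic diastereomer mixture) | COC(Br)C(Br)c1cn([Si](C(C)C)(C(C)C)C(C)C)c2ccc(O[Si](C(C)C)(C(C)C)C(C)C)cc12 | intermediate
17 | 3-[(Z)-1-bromo-2-methoxyvinyl]-1-(triisopropylsilyl)-5-(triisopropylsilyloxy)indole | CO/C=C(\Br)c1cn([Si](C(C)C)(C(C)C)C(C)C)c2ccc(O[Si](C(C)C)(C(C)C)C(C)C)cc12 | intermediate
18 | (E)-2-methoxy-1-[1-(triisopropylsilyl)-5-(triisopropylsilyloxy)indol-3-yl]vinyllithium (Li cis to OMe) | CO/C=C(\[Li])c1cn([Si](C(C)C)(C(C)C)C(C)C)c2ccc(O[Si](C(C)C)(C(C)C)C(C)C)cc12 | intermediate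
19 | rac-4-hydroxy-3-methoxy-4-[(Z)-2-methoxy-1-(1-triisopropylsilyl-5-triisopropylsilyloxyindol-3-yl)vinyl]-2-(6-prenyl-1-triisopropylsilylindol-3-yl)cyclobut-2-en-1-one | COC1=C(c2cn([Si](C(C)C)(C(C)C)C(C)C)c3cc(CC=C(C)C)ccc23)C(=O)C1(O)/C(c1cn([Si](C(C)C)(C(C)C)C(C)C)c2ccc(O[Si](C(C)C)(C(C)C)C(C)C)cc12)=C\OC | intermediate
20 | (3Z,5Z)-4-hydroxy-3,6-dimethoxy-5-(1-triisopropylsilyl-5-triisopropylsilyloxyindol-3-yl)-2-(6-prenyl-1-triisopropylsilylindol-3-yl)hexa-1,3,5-trien-1-one (dienylketene) | O=C=C(c1cn([Si](C(C)C)(C(C)C)C(C)C)c2cc(CC=C(C)C)ccc12)/C(OC)=C(O)\C(c1cn([Si](C(C)C)(C(C)C)C(C)C)c2ccc(O[Si](C(C)C)(C(C)C)C(C)C)cc12)=C/OC | intermediate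
21 | rac-4-hydroxy-3,6-dimethoxy-5-(1-triisopropylsilyl-5-triisopropylsilyloxyindol-3-yl)-2-(6-prenyl-1-triisopropylsilylindol-3-yl)cyclohexa-2,4-dien-1-one | COC1C(=O)C(c2cn([Si](C(C)C)(C(C)C)C(C)C)c3cc(CC=C(C)C)ccc23)=C(OC)C(O)=C1c1cn([Si](C(C)C)(C(C)C)C(C)C)c2ccc(O[Si](C(C)C)(C(C)C)C(C)C)cc12 | intermediate
22 | 2,5-dimethoxy-3-(1-triisopropylsilyl-5-triisopropylsilyloxyindol-3-yl)-6-(6-prenyl-1-triisopropylsilylindol-3-yl)benzene-1,4-diol | COc1c(-c2cn([Si](C(C)C)(C(C)C)C(C)C)c3ccc(O[Si](C(C)C)(C(C)C)C(C)C)cc23)c(O)c(OC)c(-c2cn([Si](C(C)C)(C(C)C)C(C)C)c3cc(CC=C(C)C)ccc23)c1O | intermediate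
23 | 3-[2,3,5,6-tetramethoxy-4-(6-prenyl-1-triisopropylsilylindol-3-yl)phenyl]-1-(triisopropylsilyl)-5-(triisopropylsilyloxy)indole | COc1c(OC)c(-c2cn([Si](C(C)C)(C(C)C)C(C)C)c3ccc(O[Si](C(C)C)(C(C)C)C(C)C)cc23)c(OC)c(OC)c1-c1cn([Si](C(C)C)(C(C)C)C(C)C)c2cc(CC=C(C)C)ccc12 | intermediate
24 | 3-[2,3,5,6-tetramethoxy-4-(6-prenyl-1H-indol-3-yl)phenyl]-1H-indol-5-ol (CNP0145408.0) | COc1c(OC)c(-c2c[nH]c3ccc(O)cc23)c(OC)c(OC)c1-c1c[nH]c2cc(CC=C(C)C)ccc12 | target

Total step count: 11.
Longest linear sequence: 8 steps (1, 2, 3, 4, 8, 9, 10, 11). The other branch (5, 6, 7) joins at step 8.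

Steps most likely to fail

Step 9. Three things may go wrong:
- Part of the material may open with the hydroxyl turning inward, so that the ketene is captured as a lactone.
- The closure may be slowed by the methoxy group that points into the forming ring.
- The very electron-rich hydroquinone may oxidise while hot or on isolation.

The fallback redesigns the substrate. It sets out from 10 and 17 and returns at 23. The addition of step 8 is repeated, but the lithium alkoxide is trapped in the flask with methyl triflate (−78 to 0 °C). This gives rac-3,4-dimethoxy-4-[(Z)-2-methoxy-1-(1-TIPS-5-TIPSO-indol-3-yl)vinyl]-2-(6-prenyl-1-TIPS-indol-3-yl)cyclobut-2-en-1-one F1. Without a free hydroxyl, lactonisation is impossible, and methoxy is also an outward-rotating donor. Thermolysis in toluene should therefore give 2,4,5-trimethoxy-3-(1-TIPS-5-TIPSO-indol-3-yl)-6-(6-prenyl-1-TIPS-indol-3-yl)phenol F2, which cannot pass to a quinone by simple air oxidation. Methylation of its single phenol (Me2SO4, K2CO3, acetone) gives 23.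

Step 8. The vinyllithium may decay by loss of lithium methoxide or by proton abstraction before it is captured. Alternatively, the hindered reagent may attack the vinylogous ester carbonyl in part, which after ring expansion would place the indoles meta.

The fallback abandons the squarate and builds the biaryl bonds by two Suzuki–Miyaura couplings. It sets out from 6 and returns at 23.
- Exchange of 6 with t-BuLi and quenching with 2-isopropoxy-4,4,5,5-tetramethyl-1,3,2-dioxaborolane gives 6-prenyl-1-TIPS-indol-3-ylboronic acid pinacol ester F3.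
- Commercial 1,2,4,5-tetramethoxybenzene is dibrominated (NBS, MeCN) to 1,4-dibromo-2,3,5,6-tetramethoxybenzene F4.
- An excess of F4 is coupled with F3 (Pd(OAc)2, SPhos, K3PO4, toluene, 90 °C) to give 3-(4-bromo-2,3,5,6-tetramethoxyphenyl)-6-prenyl-1-TIPS-indole F5.
- Commercial 5-hydroxyindole is silylated twice (NaH, TIPSCl) to 1-TIPS-5-TIPSO-indole F6.
- C–H borylation of F6 ([Ir(OMe)(cod)]2, 4,4′-di-tert-butyl-2,2′-bipyridine, B2pin2) is steered to C3 by the two bulky silyl groups and gives 1-TIPS-5-TIPSO-indol-3-ylboronic acid pinacol ester F7.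
- Coupling F5 with F7 under the same palladium conditions gives 23.

Step 7. Bromine may attack the indole nucleus. Hydrogen bromide may be lost in the wrong direction through the equally labile indolylic bromide. The doubly activated dibromide may solvolyse, or the wrong alkene geometry may prevail.

The fallback keeps electrophilic halogen away from the indole altogether. It sets out from 12 and returns at 18.
- Methoxymethyllithium (Bu3SnCH2OMe, n-BuLi, THF, −78 °C) adds to 12 to give rac-2-methoxy-1-(1-TIPS-5-TIPSO-indol-3-yl)ethanol F8.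
- MnO2 in CH2Cl2 oxidises F8 to 2-methoxy-1-(1-TIPS-5-TIPSO-indol-3-yl)ethanone F9.
- KN(SiMe3)2 and PhNTf2 convert the chelated enolate of F9 into (Z)-2-methoxy-1-(1-TIPS-5-TIPSO-indol-3-yl)vinyl trifluoromethanesulfonate F10.
- Stannylation of F10 (Me3SnSnMe3, Pd(PPh3)4, LiCl, THF, 60 °C) with retention gives (Z)-[2-methoxy-1-(1-TIPS-5-TIPSO-indol-3-yl)vinyl]trimethylstannane F11.
- Tin–lithium exchange of F11 with MeLi (THF, −78 °C) gives 18, which is used as in step 8.

Further compounds
F1 | step 9 | rac-3,4-dimethoxy-4-[(Z)-2-methoxy-1-(1-triisopropylsilyl-5-triisopropylsilyloxyindol-3-yl)vinyl]-2-(6-prenyl-1-triisopropylsilylindol-3-yl)cyclobut-2-en-1-one | COC1=C(c2cn([Si](C(C)C)(C(C)C)C(C)C)c3cc(CC=C(C)C)ccc23)C(=O)C1(OC)/C(c1cn([Si](C(C)C)(C(C)C)C(C)C)c2ccc(O[Si](C(C)C)(C(C)C)C(C)C)cc12)=C\OC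
F2 | step 9 | 2,4,5-trimethoxy-3-(1-triisopropylsilyl-5-triisopropylsilyloxyindol-3-yl)-6-(6-prenyl-1-triisopropylsilylindol-3-yl)phenol | COc1c(O)c(-c2cn([Si](C(C)C)(C(C)C)C(C)C)c3cc(CC=C(C)C)ccc23)c(OC)c(OC)c1-c1cn([Si](C(C)C)(C(C)C)C(C)C)c2ccc(O[Si](C(C)C)(C(C)C)C(C)C)cc12
F3 | step 8 | 6-prenyl-1-(triisopropylsilyl)indol-3-ylboronic acid pinacol ester | CC(C)=CCc1ccc2c(B3OC(C)(C)C(C)(C)O3)cn([Si](C(C)C)(C(C)C)C(C)C)c2c1
F4 | step 8 | 1,4-dibromo-2,3,5,6-tetramethoxybenzene | COc1c(Br)c(OC)c(OC)c(Br)c1OC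
F5 | step 8 | 3-(4-bromo-2,3,5,6-tetramethoxyphenyl)-6-prenyl-1-(triisopropylsilyl)indole | COc1c(Br)c(OC)c(OC)c(-c2cn([Si](C(C)C)(C(C)C)C(C)C)c3cc(CC=C(C)C)ccc23)c1OC
F6 | step 8 | 1-(triisopropylsilyl)-5-(triisopropylsilyloxy)indole | CC(C)[Si](C(C)C)(C(C)C)Oc1ccc2c(ccn2[Si](C(C)C)(C(C)C)C(C)C)c1
F7 | step 8 | 1-(triisopropylsilyl)-5-(triisopropylsilyloxy)indol-3-ylboronic acid pinacol ester | CC(C)[Si](C(C)C)(C(C)C)Oc1ccc2c(c1)c(B1OC(C)(C)C(C)(C)O1)cn2[Si](C(C)C)(C(C)C)C(C)C
F8 | step 7 | rac-2-methoxy-1-[1-(triisopropylsilyl)-5-(triisopropylsilyloxy)indol-3-yl]ethanol | COCC(O)c1cn([Si](C(C)C)(C(C)C)C(C)C)c2ccc(O[Si](C(C)C)(C(C)C)C(C)C)cc12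
F9 | step 7 | 2-methoxy-1-[1-(triisopropylsilyl)-5-(triisopropylsilyloxy)indol-3-yl]ethanone | COCC(=O)c1cn([Si](C(C)C)(C(C)C)C(C)C)c2ccc(O[Si](C(C)C)(C(C)C)C(C)C)cc12
F10 | step 7 | (Z)-2-methoxy-1-[1-(triisopropylsilyl)-5-(triisopropylsilyloxy)indol-3-yl]vinyl trifluoromethanesulfonate | CO/C=C(\OS(=O)(=O)C(F)(F)F)c1cn([Si](C(C)C)(C(C)C)C(C)C)c2ccc(O[Si](C(C)C)(C(C)C)C(C)C)cc12
F11 | step 7 | (Z)-{2-methoxy-1-[1-(triisopropylsilyl)-5-(triisopropylsilyloxy)indol-3-yl]vinyl}trimethylstannane | CO/C=C(\[Sn](C)(C)C)c1cn([Si](C(C)C)(C(C)C)C(C)C)c2ccc(O[Si](C(C)C)(C(C)C)C(C)C)cc12
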